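**Plan**
Retrosynthesis: the pyranone ring is opened at O1–C2 and its C4 carbonyl is traced back to a C4=N unit, which reveals a 3-aryl-5-alkylisoxazole. That ring is cut at C3–C4 and C2–O into an aryl nitrile oxide and a terminal alkyne, and the side chain is cut at C2'–C3' into heptynoic acid and a malonate half ester.
Enabling feature: C2–C3–C4 of the pyranone ring is a 1,3-dioxygenated three-carbon unit bound to C4a of the benzene ring, and C4a lies between oxygen-bearing C5 and C8a. C4 can therefore arrive as the carbon of a doubly ortho-shielded, isolable nitrile oxide, and C2–C3 as a C≡C–H group.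
Forward: the benzene ring is bought. The two fragments (three and two steps) are joined in step 6 with closure of the isoxazole ring, step 7 opens that ring reductively, and step 8 closes the pyranone ring.
Stereochemistry: the only stereocentre, (S)-C3' of the heptanoate chain, comes from an enzymatic reduction of the β-keto ester in step 5 and is a spectator afterwards.

Key step: step 6

Assumption: the ketoreductase of step 5 is picked from a commercial screening panel, which normally holds enzymes of both facial preferences for 3-oxoalkanoates. The enzyme giving the (S)-alcohol is used, and the configuration of 10 is verified before the fragments are joined.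

Step 1
Reactants: 1 2-hydroxy-4,6-dimethoxybenzaldehyde; 2 benzyl bromide
Product: 3 2-(benzyloxy)-4,6-dimethoxybenzaldehyde
Conditions: K2CO3, DMF, 60 °C
Reagents that add atoms: none
Why: Williamson ether synthesis, in which carbonate deprotonates the hydrogen-bonded phenol and the phenoxide displaces bromide from the benzylic halide by SN2, while the aldehyde and the methyl ethers are inert.

Step 2
Reactants: 3 2-(benzyloxy)-4,6-dimethoxybenzaldehyde
Product: 4 (E)-2-(benzyloxy)-4,6-dimethoxybenzaldehyde oxime
Conditions: NH2OH·HCl, NaOAc, EtOH/H2O, 60 °C
Reagents that add atoms: hydroxylamine hydrochloride, NO.Cl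
Why: Oxime condensation, in which buffered hydroxylamine adds to the aldehyde and water is lost to give the less crowded (E)-aldoxime, although either geometry would serve in step 3.

Step 3
Reactants: 4 (E)-2-(benzyloxy)-4,6-dimethoxybenzaldehyde oxime
Product: 5 2-(benzyloxy)-4,6-dimethoxybenzonitrile oxide
Conditions: PhI(OAc)2, TFA (cat.), MeOH, 0 °C; aq. NaHCO3 wash
Reagents that add atoms: none
Why: Hypervalent-iodine dehydrogenation of an aldoxime, in which ligand exchange at trivalent iodine is followed by loss of iodobenzene and acetic acid; the oxidant carries no electrophilic halogen that could attack the very electron-rich ring, and the two ortho alkoxy groups block furoxan formation, so 5 should be isolable.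

Step 4
Reactants: 6 hept-6-ynoic acid; 7 potassium methyl malonate
Product: 9 methyl 3-oxonon-8-ynoate, via acyl imidazolide 8 (not isolated)
Conditions: CDI, THF, rt; then 7, MgCl2, THF, rt to 40 °C; 1 M HCl work-up
Reagents that add atoms: 1,1'-carbonyldiimidazole, O=C(n1ccnc1)n1ccnc1 (supplies the imidazolyl group of 8; none of its atoms remains in 9)
Why: Masamune–Brooks homologation, in which the acyl imidazolide C-acylates the magnesium enolate of the malonate half ester and the adduct decarboxylates, in a medium too weakly basic to touch the terminal alkyne.

Step 5
Reactants: 9 methyl 3-oxonon-8-ynoate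
Product: 10 methyl (S)-3-hydroxynon-8-ynoate
Conditions: (S)-selective ketoreductase (commercial panel), NADP+ (cat.), iPrOH, phosphate buffer pH 7, 30 °C
Reagents that add atoms: none
Why: Biocatalytic asymmetric ketone reduction, in which the binding pocket of the enzyme exposes only the Re face of the C3 carbonyl to NADPH and so sets the (S)-centre, isopropanol recycles the cofactor, and the alkyne, which a metal-catalysed hydrogenation would endanger, is left alone.

Step 6
Reactants: 5 2-(benzyloxy)-4,6-dimethoxybenzonitrile oxide; 10 methyl (S)-3-hydroxynon-8-ynoate
Product: 11 methyl (S)-7-{3-[2-(benzyloxy)-4,6-dimethoxyphenyl]isoxazol-5-yl}-3-hydroxyheptanoate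
Conditions: toluene, 80 °C
Reagents that add atoms: none
Why: The nitrile oxide adds across the C≡C bond in a concerted, asynchronous thermal Huisgen 1,3-dipolar cycloaddition, in which the dipole carbon (future C4) bonds to the terminal alkyne carbon (future C3) and the dipole oxygen to the internal alkyne carbon (future C2), with no reagent, acid or base present. The closest known reaction type is the addition of isolable 2,6-disubstituted benzonitrile oxides to 1-alkynes, which gives 3-aryl-5-alkylisoxazoles. The one ring formed, the five-membered isoxazole, is closed by an intermolecular (3+2) cycloaddition that takes C–N–O from 5 and two carbons from 10 and is aromatic as formed, so no oxidation has to follow. No stereocentre is created, and the remote (S)-carbinol centre cannot epimerise, eliminate or undergo retro-aldol cleavage in a neutral medium. The step needs 3,5- over 3,4-regioselectivity, which is secured because the aryl-laden dipole carbon goes to the unhindered CH terminus, where the larger alkyne HOMO coefficient also meets the larger LUMO coefficient of the dipole. It also needs the dipole to outlast a slow reaction, which the methoxy and benzyloxy groups flanking the CNO unit secure by blocking dimerisation, while the absence of base keeps the free hydroxyl from adding to the dipole.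

Step 7
Reactants: 11 methyl (S)-7-{3-[2-(benzyloxy)-4,6-dimethoxyphenyl]isoxazol-5-yl}-3-hydroxyheptanoate
Product: 12 methyl (3S,9Z)-10-amino-3-hydroxy-10-(2-hydroxy-4,6-dimethoxyphenyl)-8-oxodec-9-enoate
Conditions: H2 (1 atm), 10% Pd/C, MeOH, rt
Reagents that add atoms: none
Why: Catalytic hydrogenolysis, in which the weak isoxazole N–O bond and the benzylic C–O bond are both cleaved on palladium to give a hydrogen-bonded (Z)-vinylogous amide that resists further reduction, with ester, alcohol and aryl methyl ethers unaffected.

Step 8
Reactants: 12 methyl (3S,9Z)-10-amino-3-hydroxy-10-(2-hydroxy-4,6-dimethoxyphenyl)-8-oxodec-9-enoate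
Product: 14 penithochromone Q, via 1,3-diketone 13 (not isolated)
Conditions: 2 M aq. HCl, MeOH, 60 °C
Reagents that add atoms: water, O
Why: Acid hydrolysis of the enaminone to the 1,3-diketone with loss of ammonia, followed by cyclodehydration of the o-hydroxyaryl 1,3-diketone as in the closing stage of a Baker–Venkataraman chromone synthesis; the phenol adds to the C2 ketone and water leaves, methanol as solvent preserves the methyl ester, and the distant carbinol centre is not involved.

**Compound list**
1 | 2-hydroxy-4,6-dimethoxybenzaldehyde | COc1cc(O)c(C=O)c(OC)c1 | starting material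
2 | benzyl bromide | BrCc1ccccc1 | starting material
3 | 2-(benzyloxy)-4,6-dimethoxybenzaldehyde | COc1cc(OC)c(C=O)c(OCc2ccccc2)c1 | intermediate
4 | (E)-2-(benzyloxy)-4,6-dimethoxybenzaldehyde oxime | COc1cc(OC)c(/C=N/O)c(OCc2ccccc2)c1 | intermediate
5 | 2-(benzyloxy)-4,6-dimethoxybenzonitrile oxide | COc1cc(OC)c(C#[N+][O-])c(OCc2ccccc2)c1 | intermediate
6 | hept-6-ynoic acid | C#CCCCCC(=O)O | starting material
7 | potassium methyl malonate | COC(=O)CC(=O)[O-].[K+] | starting material
8 | 1-(imidazol-1-yl)hept-6-yn-1-one (acyl imidazolide) | C#CCCCCC(=O)n1ccnc1 | intermediate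
9 | methyl 3-oxonon-8-ynoate | COC(=O)CC(=O)CCCCC#C | intermediate
10 | methyl (S)-3-hydroxynon-8-ynoate | COC(=O)C[C@@H](O)CCCCC#C | intermediate
11 | methyl (S)-7-{3-[2-(benzyloxy)-4,6-dimethoxyphenyl]isoxazol-5-yl}-3-hydroxyheptanoate | COC(=O)C[C@@H](O)CCCCc1cc(-c2c(OC)cc(OC)cc2OCc2ccccc2)no1 | intermediate
12 | methyl (3S,9Z)-10-amino-3-hydroxy-10-(2-hydroxy-4,6-dimethoxyphenyl)-8-oxodec-9-enoate | COC(=O)C[C@@H](O)CCCCC(=O)/C=C(\N)c1c(O)cc(OC)cc1OC | intermediate
13 | methyl (S)-3-hydroxy-10-(2-hydroxy-4,6-dimethoxyphenyl)-8,10-dioxodecanoate (1,3-diketone) | COC(=O)C[C@@H](O)CCCCC(=O)CC(=O)c1c(O)cc(OC)cc1OC | intermediate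
14 | penithochromone Q, methyl (S)-7-(5,7-dimethoxy-4-oxo-4H-chromen-2-yl)-3-hydroxyheptanoate | COC(=O)C[C@@H](O)CCCCc1cc(=O)c2c(OC)cc(OC)cc2o1 | target

Total step count: 8
Longest linear sequence: 6 steps (steps 1, 2, 3, 6, 7, 8 from 1)

**Steps most likely to fail**

Risk 1, step 6. The shielded, electron-rich dipole may add only sluggishly to an unactivated alkyne. Thermal isomerisation of the dipole or its slow dimerisation could then compete, and regiocontrol could be incomplete. The fallback sets out from 10. Semi-hydrogenation over Pd/CaCO3 poisoned with Pb(OAc)2, with quinoline, should give methyl (S)-3-hydroxynon-8-enoate F1. Its monosubstituted alkene is a faster dipolarophile for 5 and places its substituent at the 5-position. The cycloaddition in toluene should give methyl (3S)-7-{3-[2-(benzyloxy)-4,6-dimethoxyphenyl]-4,5-dihydroisoxazol-5-yl}-3-hydroxyheptanoate F2 as a pair of ring epimers, which does not matter for what follows. Dehydrogenation with activated MnO2 in hot toluene removes that extra centre, leaves the unactivated secondary alcohol alone, and comes back to the route at 11.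

Risk 2, step 7. The two hydrogenolyses may run at unequal rates. The reaction could stall after loss of the benzyl group with the N–O bond intact, or forcing conditions could over-reduce the enaminone. The fallback sets out from 11 and separates the two cleavages. Mo(CO)6 and water in MeCN at reflux cleave only the N–O bond by electron transfer from zerovalent molybdenum. This should give methyl (3S,9Z)-10-amino-10-[2-(benzyloxy)-4,6-dimethoxyphenyl]-3-hydroxy-8-oxodec-9-enoate F3. A short, mild hydrogenolysis over Pd/C then removes only the benzyl ether and comes back to the route at 12.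

Risk 3, step 5. The enzymes at hand may show poor facial selectivity, the wrong sense of reduction, or low conversion of the lipophilic keto ester. The fallback sets out from 9 and postpones the reduction until the alkyne is consumed. Cycloaddition of 9 with 5 under the neutral conditions of step 6 should give methyl 7-{3-[2-(benzyloxy)-4,6-dimethoxyphenyl]isoxazol-5-yl}-3-oxoheptanoate F4. A Noyori asymmetric hydrogenation with RuCl2[(S)-BINAP] and H2 in MeOH follows. Its sense for 3-oxoalkanoates is well established, the (S)-ligand giving the (S)-alcohol, and the sequence comes back to the route at 11.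

**Further compounds**
F1 | step 6 | methyl (S)-3-hydroxynon-8-enoate | COC(=O)C[C@@H](O)CCCCC=C
F2 | step 6 | methyl (3S)-7-{3-[2-(benzyloxy)-4,6-dimethoxyphenyl]-4,5-dihydroisoxazol-5-yl}-3-hydroxyheptanoate | COC(=O)C[C@@H](O)CCCCC1CC(c2c(OC)cc(OC)cc2OCc2ccccc2)=NO1
F3 | step 7 | methyl (3S,9Z)-10-amino-10-[2-(benzyloxy)-4,6-dimethoxyphenyl]-3-hydroxy-8-oxodec-9-enoate | COC(=O)C[C@@H](O)CCCCC(=O)/C=C(\N)c1c(OC)cc(OC)cc1OCc1ccccc1
F4 | step 5 | methyl 7-{3-[2-(benzyloxy)-4,6-dimethoxyphenyl]isoxazol-5-yl}-3-oxoheptanoate | COC(=O)CC(=O)CCCCc1cc(-c2c(OC)cc(OC)cc2OCc2ccccc2)no1
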